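1. The vessel was closed, stirred and isothermal. Into it went substrate, added ligand and 65 µM of precatalyst, and target appeared after an induction period.

| flask | substrate | precatalyst | added ligand | remark | time |
|---|---|---|---|---|---|
| red | 0.015 M | 65 µM | 0.36 mM | run made earlier |  |
| amber | 0.024 M | 65 µM | 0.36 mM | run made earlier |  |
| violet | 0.046 M | 65 µM | 0.36 mM | run made earlier |  |
| ochre | 0.050 M | 65 µM | 0.81 mM | run made earlier |  |
| eta | 0.012 M | 65 µM | 1.5 mM |  | 5.0 h |
| zeta | 0.050 M | 65 µM | 0.36 mM |  | 5.0 h |

| run | time / h | target / % | substrate / % |
|---|---|---|---|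
| red | 0.417 | 0 | 100 |
| red | 0.833 | 1 | 99 |
| red | 1.33 | 4 | 95 |
| red | 2.50 | 14 | 83 |
| red | 5.00 | 38 | 68 |
| amber | 0.417 | 2 | 97 |
| amber | 0.833 | 0 | 97 |
| amber | 1.33 | 5 | 95 |
| amber | 2.50 | 14 | 90 |
| amber | 5.00 | 28 | 71 |
| violet | 0.417 | 0 | 98 |
| violet | 0.833 | 0 | 100 |
| violet | 1.33 | 1 | 97 |
| violet | 2.50 | 8 | 94 |
| violet | 5.00 | 24 | 81 |
| ochre | 0.417 | 4 | 99 |
| ochre | 1.33 | 1 | 95 |
| ochre | 2.50 | 3 | 92 |
| ochre | 4.00 | 8 | 91 |
| ochre | 5.00 | 16 | 88 |

(standard deviation of a reading: 2 percentage points)



* the flask that ends with the higher amount of target, in percent of the substrate charged, or "neither" when 2 percentage points or less lies between them (eta / zeta / neither)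
* final target, as a percentage of the substrate charged, in eta
* final target, as a percentage of the substrate charged, in zeta

2. Eta looked almost like red: [substrate] was 0.012 M against 0.015 M. But [added ligand] was 1.5 mM against 0.36 mM. So I followed one free catalyst molecule to a fork I supposed: it meets substrate and works, or meets added ligand and idles. The odds then follow the fork ratio, [added ligand]/[substrate], which was 0.125 in eta and 0.0240 in red.

3. I took T as the target concentration at 5.0 h, with precatalyst and time held. It read 5.70 mM in red, at the fork ratio above, and 11.0 mM in violet, at 0.00783. I supposed the reciprocal of T to be straight in the fork ratio. These two readings then gave 0.00944 as the crossover ratio, the fork ratio at which working and idle catalyst stand equal, and a ceiling on T of 20.2 mM. Ochre, left out of this reckoning, came to 14.9% and read 16%.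

4. My reckoning gave eta 11.8%, against the 38% read in red. Zeta, at a fork ratio of 0.00720, came to 22.9%, so I expected zeta to end higher.

5. The forecast named zeta, with 23% for zeta and 18% for eta, the eta figure being above mine, and it said “the eta estimate is the less certain of the two”.

6. The flasks gave zeta as the higher, with 21.0% in zeta and 11.6% in eta.

    substrate + free catalyst → catalyst intermediate A (k = 69.0 /M/s)
    catalyst intermediate A → catalyst intermediate B (k = 1.20 /s)
    catalyst intermediate B → free catalyst + target (k = 0.0240 /s)
    free catalyst + added ligand ⇌ idle complex, settled at all times (K = 2.70 × 10⁵ /M)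
    free catalyst + target → free catalyst + over-reaction product (k = 0.120 /M/s)
    precatalyst ⇌ free catalyst (K = 17.0, k = 1.50 × 10⁻⁴ /s)

The largest single effect on target in eta was the tying up of free catalyst and added ligand as idle complex, acting together with the reading at 5.0 h and not at 50.0 h: eta without that tying up gave 97.2%, and eta read at 50.0 h gave 85.1%, against 11.6%. At 5.00 h the fork ratio in eta was 0.136, so the crossover ratio foretold 0.0693 catalyst intermediate B per idle complex, and eta held 0.0782. In zeta, where catalyst intermediate B was the resting state of the round, the fork ratio of 0.00846 foretold 1.12, and zeta held 1.26.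

The runs stem from a simulated flask for substances that don't exist; noise was put on by code.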